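Atoms are numbered along the oxylipin chain (C1 lactone carbonyl, C22 methyl). Everything rests on cutting C14–C15 inside the (Z)-homoallylic carbinol C14(OH)–C15H2–C16=C17, the retron of an allylboration with allylic transposition. In the last step the unprotected γ-hydroxy enal C1–C14 (eight-membered lactone ring, trans-cyclopropane ring, C11 carbinol) meets (S)-oct-1-en-3-ylboronic ester, whose boron sits on C17 and whose terminal CH2 becomes C15. One closed chair transition state forms C14–C15, sets C14 by 1,3-chirality transfer, shifts the alkene to C16=C17 and fixes it as Z. The precursor therefore shows a vinyl group and a C–B stereocentre, both absent from the product.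

Key step: step 9

Assumption: the facial preferences of the chiral controllers follow their usual models ((R)-TRIP gives re-face allylboration, (−)-MIB gives si-face alkenylzinc addition, (−)-sparteine removes the pro-S hydrogen), and each controller is taken as purchasable in both enantiomeric forms.

Step 1
Reactants: 1 hexan-1-ol
Product: 2 hexyl N,N-diisopropylcarbamate
Conditions: iPr2NCOCl, Et3N, CH2Cl2, reflux
Reagents that add atoms: N,N-diisopropylcarbamoyl chloride, CC(C)N(C(C)C)C(=O)Cl
Why: Carbamoylation of a primary alcohol (acyl substitution) installs the group that directs the lithiation and later leaves in the borylation, and no stereocentre is formed.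

Step 2
Reactants: 2 hexyl N,N-diisopropylcarbamate; 3 vinylboronic acid pinacol ester
Product: 6 (S)-oct-1-en-3-ylboronic acid pinacol ester, via lithiated carbamate 4 (not isolated), via boronate complex 5 (not isolated)
Conditions: sBuLi, (+)-sparteine, Et2O, −78 °C; 3, −78 °C; then reflux; H2O
Reagents that add atoms: none
Why: In this sparteine-mediated asymmetric lithiation–borylation the diamine selects the pro-R hydrogen, borylation proceeds with retention, and the Matteson-type 1,2-metallate shift of the vinyl group expels the carbamate with inversion, so the C–B stereocentre (future C17) should be set as S.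

Step 3
Reactants: 7 (E)-4,4-dimethoxybut-2-enal; 8 allylboronic acid pinacol ester
Product: 10 (4R,2E)-1,1-dimethoxyhepta-2,6-dien-4-ol, via pinacol borate 9 (not isolated)
Conditions: (R)-TRIP [(R)-3,3′-bis(2,4,6-triisopropylphenyl)-1,1′-binaphthyl-2,2′-diyl hydrogen phosphate] (5 mol %), 4 Å molecular sieves, toluene, −30 °C; then aq. NaHCO3
Reagents that add atoms: none
Why: Chiral-phosphoric-acid-catalysed allylboration through a closed chair transition state, in which the catalyst pocket exposes the re face of the enal, should set C7 as R, while the anhydrous medium leaves the dimethyl acetal untouched.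

Step 4
Reactants: 10 (4R,2E)-1,1-dimethoxyhepta-2,6-dien-4-ol
Product: 11 (R)-1-[(1R,2R)-2-(dimethoxymethyl)cyclopropyl]but-3-en-1-ol
Conditions: Et2Zn, CH2I2, CH2Cl2, −20 to 0 °C; aq. NH4Cl
Reagents that add atoms: diiodomethane, ICI
Why: In this hydroxyl-directed Simmons–Smith cyclopropanation (Furukawa variant) the zinc alkoxide of the conformer with least allylic 1,3-strain (C7–H eclipsing the alkene) delivers CH2 to the face syn to oxygen, which should set C8 and C10 as R,R, carry the E geometry over into the trans ring, and favour the allylic alkene flanked by alkoxide and acetal donors over the remote monosubstituted one.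

Step 5
Reactants: 11 (R)-1-[(1R,2R)-2-(dimethoxymethyl)cyclopropyl]but-3-en-1-ol; 12 pent-4-enoyl chloride
Product: 13 (R)-1-[(1R,2R)-2-(dimethoxymethyl)cyclopropyl]but-3-en-1-yl pent-4-enoate
Conditions: Et3N, DMAP (cat.), CH2Cl2, 0 °C to rt
Reagents that add atoms: none
Why: DMAP-catalysed O-acylation takes place at oxygen with retention at C7, brings in C1–C4 with the second terminal alkene, and stays basic enough to spare the acetal.

Step 6
Reactants: 13 (R)-1-[(1R,2R)-2-(dimethoxymethyl)cyclopropyl]but-3-en-1-yl pent-4-enoate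
Product: 14 (8R,5Z)-8-[(1R,2R)-2-(dimethoxymethyl)cyclopropyl]-3,4,7,8-tetrahydro-2H-oxocin-2-one
Conditions: second-generation Grubbs catalyst (5–10 mol %), CH2Cl2 (1 mM), reflux
Reagents that add atoms: none
Why: Ring-closing metathesis of two monosubstituted alkenes at high dilution, driven by loss of ethene, should close the eight-membered lactone, whose size allows only the Z geometry at C4=C5.

Step 7
Reactants: 14 (8R,5Z)-8-[(1R,2R)-2-(dimethoxymethyl)cyclopropyl]-3,4,7,8-tetrahydro-2H-oxocin-2-one
Product: 15 (1R,2R)-2-[(2R,4Z)-8-oxo-3,6,7,8-tetrahydro-2H-oxocin-2-yl]cyclopropane-1-carbaldehyde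
Conditions: TsOH·H2O (cat.), acetone/H2O, rt
Reagents that add atoms: water, O
Why: Acid-catalysed acetal hydrolysis unmasks the C11 aldehyde under conditions that the lactone, the Z alkene and the configurationally robust cyclopropane carbons should tolerate.

Step 8
Reactants: 15 (1R,2R)-2-[(2R,4Z)-8-oxo-3,6,7,8-tetrahydro-2H-oxocin-2-yl]cyclopropane-1-carbaldehyde; 16 3,3-diethoxyprop-1-yne
Product: 20 (4R,2E)-4-hydroxy-4-{(1R,2R)-2-[(2R,4Z)-8-oxo-3,6,7,8-tetrahydro-2H-oxocin-2-yl]cyclopropyl}but-2-enal, via alkenylborane 17 (not isolated), via alkenylzinc 18 (not isolated), via acetal alcohol 19 (not isolated)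
Conditions: 16, Cy2BH, toluene, 0 °C to rt; Me2Zn, −78 °C; (+)-MIB [(2R)-3-exo-morpholinoisoborneol] (5 mol %), 15, −10 °C; then 0.1 M aq. HCl, THF, 0 °C
Reagents that add atoms: water, O
Why: Syn hydroboration fixes C12=C13 as E, boron-to-zinc transmetalation gives an alkenylzinc that tolerates the lactone, the amino-alcohol-catalysed asymmetric alkenylzinc addition should attack the re face of the aldehyde under ligand control to set C11 as R, and dilute acid then cleaves the very labile enal acetal.

Step 9
Reactants: 20 (4R,2E)-4-hydroxy-4-{(1R,2R)-2-[(2R,4Z)-8-oxo-3,6,7,8-tetrahydro-2H-oxocin-2-yl]cyclopropyl}but-2-enal; 6 (S)-oct-1-en-3-ylboronic acid pinacol ester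
Product: 22 target, via C14 pinacol borate 21 (not isolated)
Conditions: 6 (1.3 equiv), (S)-TRIP (10 mol %), 4 Å molecular sieves, toluene, −40 °C; then pH 7 buffer
Reagents that add atoms: none
Why: The aldehyde oxygen of 20 binds the boron of 6 and the allyl unit is transferred through a closed six-membered Zimmerman–Traxler chair, the former =CH2 (C15) bonding to C14 on the allyl face that carries boron while the double bond moves to C16=C17; the phosphoric acid activates the boronate by hydrogen bonds to a pinacol oxygen and the formyl hydrogen, and buffer hydrolysis of borate 21 releases the diol. The closest known reaction type is the chiral-phosphoric-acid-catalysed Z-selective allylboration of aldehydes with α-substituted secondary allylboronic esters. No ring is closed. C14 is controlled by 1,3-chirality transfer from the S-configured C–B carbon, because the chair with the enal residue equatorial and the pentyl group pseudo-axial presents the si face of the aldehyde and should give 14S, a preference that (S)-TRIP shares and reinforces. The step needs Z over E selectivity, which is secured by the pentyl group escaping the pinacol methyl groups into the pseudo-axial position and by the competing pseudo-equatorial chair having to use the re face that the catalyst disfavours. It also needs chemoselectivity for the aldehyde, which is secured because the lactone is inert to boronic esters and the C11 hydroxyl, held away from C14 by the E alkene, can neither chelate boron in the chair nor displace pinacol, so the four existing stereocentres stay untouched.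

Compound list
1 | hexan-1-ol | CCCCCCO | starting material
2 | hexyl N,N-diisopropylcarbamate | CCCCCCOC(=O)N(C(C)C)C(C)C | intermediate
3 | vinylboronic acid pinacol ester | C=CB1OC(C)(C)C(C)(C)O1 | starting material
4 | (R)-1-lithiohexyl N,N-diisopropylcarbamate as its (+)-sparteine complex (diamine omitted from the SMILES) | [Li][C@H](CCCCC)OC(=O)N(C(C)C)C(C)C | intermediate
5 | lithium [(R)-1-(diisopropylcarbamoyloxy)hexyl](vinyl)(pinacolato)borate | [Li+].C=C[B-]1(OC(C)(C)C(C)(C)O1)[C@H](CCCCC)OC(=O)N(C(C)C)C(C)C | intermediate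
6 | (S)-oct-1-en-3-ylboronic acid pinacol ester | C=C[C@H](CCCCC)B1OC(C)(C)C(C)(C)O1 | intermediate
7 | (E)-4,4-dimethoxybut-2-enal | COC(OC)/C=C/C=O | starting material
8 | allylboronic acid pinacol ester | C=CCB1OC(C)(C)C(C)(C)O1 | starting material
9 | O-pinacolboryl derivative of 10 | COC(OC)/C=C/[C@H](OB1OC(C)(C)C(C)(C)O1)CC=C | intermediate
10 | (4R,2E)-1,1-dimethoxyhepta-2,6-dien-4-ol | COC(OC)/C=C/[C@H](O)CC=C | intermediate
11 | (R)-1-[(1R,2R)-2-(dimethoxymethyl)cyclopropyl]but-3-en-1-ol | COC(OC)[C@@H]1C[C@H]1[C@H](O)CC=C | intermediate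
12 | pent-4-enoyl chloride | C=CCCC(=O)Cl | starting material
13 | (R)-1-[(1R,2R)-2-(dimethoxymethyl)cyclopropyl]but-3-en-1-yl pent-4-enoate | COC(OC)[C@@H]1C[C@H]1[C@@H](CC=C)OC(=O)CCC=C | intermediate
14 | (8R,5Z)-8-[(1R,2R)-2-(dimethoxymethyl)cyclopropyl]-3,4,7,8-tetrahydro-2H-oxocin-2-one | COC(OC)[C@@H]1C[C@H]1[C@H]1C/C=C\CCC(=O)O1 | intermediate
15 | (1R,2R)-2-[(2R,4Z)-8-oxo-3,6,7,8-tetrahydro-2H-oxocin-2-yl]cyclopropane-1-carbaldehyde | O=C[C@@H]1C[C@H]1[C@H]1C/C=C\CCC(=O)O1 | intermediate
16 | 3,3-diethoxyprop-1-yne | C#CC(OCC)OCC | starting material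
17 | (E)-(3,3-diethoxyprop-1-enyl)dicyclohexylborane | CCOC(OCC)/C=C/B(C1CCCCC1)C1CCCCC1 | intermediate
18 | (E)-(3,3-diethoxyprop-1-enyl)(methyl)zinc | CCOC(OCC)/C=C/[Zn]C | intermediate
19 | diethyl acetal of 20, (11R,12E) | CCOC(OCC)/C=C/[C@@H](O)[C@@H]1C[C@H]1[C@H]1C/C=C\CCC(=O)O1 | intermediate
20 | (4R,2E)-4-hydroxy-4-{(1R,2R)-2-[(2R,4Z)-8-oxo-3,6,7,8-tetrahydro-2H-oxocin-2-yl]cyclopropyl}but-2-enal | O=C/C=C/[C@@H](O)[C@@H]1C[C@H]1[C@H]1C/C=C\CCC(=O)O1 | intermediate
21 | C14 O-pinacolboryl derivative of 22 | CCCCC/C=C\C[C@H](OB2OC(C)(C)C(C)(C)O2)/C=C/[C@@H](O)[C@@H]1C[C@H]1[C@H]1C/C=C\CCC(=O)O1 | intermediate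
22 | target, (7R,8R,10R,11R,14S,4Z,12E,16Z) | CCCCC/C=C\C[C@H](O)/C=C/[C@@H](O)[C@@H]1C[C@H]1[C@H]1C/C=C\CCC(=O)O1 | target

Total step count: 9. Longest linear sequence: 7 (steps 3 to 9).

**Steps most likely to fail**

**Step 9.** Z/E control may erode if the pentyl group takes the pseudo-equatorial position. The reaction may also slow down, with a poorly selective background addition, if the free C11 hydroxyl ties up the phosphoric acid.
- This fallback separates alkene geometry from bond formation. It sets out from 20 and comes back at 22.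
- Commercial oct-2-yn-1-ol is treated with methyl chloroformate and pyridine to give oct-2-yn-1-yl methyl carbonate F1.
- SN2′ borylation (CuCl, KOtBu, Xantphos, B2pin2, THF) gives octa-1,2-dien-3-ylboronic acid pinacol ester F2.
- (S)-TRIP-catalysed propargylation of 20 with F2 forms the same C14–C15 bond by SE2′ attack of the allene CH2. It passes through the C14 pinacol borate F3 and gives, after buffer work-up, the 16,17-didehydro derivative of the target, F4.
- Semihydrogenation (H2, Pd/CaCO3 poisoned with Pb(OAc)2, quinoline) then delivers the Z alkene of 22.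

**Step 6.** Intermolecular metathesis (oligomerisation) may outrun ring closure, because of the strain of the eight-membered ring and the s-trans preference of the ester.
- This fallback closes the ring at the C–O bond instead. It sets out from 11 and comes back at 14.
- Z-selective cross-metathesis of 11 with commercial methyl pent-4-enoate uses the cyclometalated catalyst Ru(κ2-NO3)(=CH-C6H4-2-OiPr)(C,C-chelating N-adamantyl-N′-(2,6-diisopropylphenyl)imidazolin-2-ylidene). It gives methyl (7R,4Z)-7-[(1R,2R)-2-(dimethoxymethyl)cyclopropyl]-7-hydroxyhept-4-enoate F5.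
- LiOH in THF/H2O gives the corresponding seco acid F6.
- Yamaguchi lactonisation follows (2,4,6-trichlorobenzoyl chloride, Et3N; then DMAP, toluene, high dilution). It passes through the mixed anhydride F7 and gives 14.

**Step 4.** The terminal alkene may also be cyclopropanated, and discrimination between the two faces of the E alkene may be too weak.
- This fallback builds the ring before the terminal alkene exists and under reagent control. It sets out from 7 and comes back at 11.
- NaBH4 in MeOH gives (E)-4,4-dimethoxybut-2-en-1-ol F8.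
- Charette asymmetric cyclopropanation uses Zn(CH2I)2·DME and (4S,5S)-2-butyl-N,N,N′,N′-tetramethyl-1,3,2-dioxaborolane-4,5-dicarboxamide in CH2Cl2. It gives [(1R,2R)-2-(dimethoxymethyl)cyclopropyl]methanol F9.
- Dess–Martin oxidation gives (1R,2R)-2-(dimethoxymethyl)cyclopropane-1-carbaldehyde F10.
- (R)-TRIP-catalysed allylboration with 8 passes through the pinacol borate F11 and gives 11.

Further compounds
F1 | step 9 | oct-2-yn-1-yl methyl carbonate | CCCCCC#CCOC(=O)OC
F2 | step 9 | octa-1,2-dien-3-ylboronic acid pinacol ester | C=C=C(CCCCC)B1OC(C)(C)C(C)(C)O1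
F3 | step 9 | C14 O-pinacolboryl derivative of F4 | CCCCCC#CC[C@H](OB2OC(C)(C)C(C)(C)O2)/C=C/[C@@H](O)[C@@H]1C[C@H]1[C@H]1C/C=C\CCC(=O)O1
F4 | step 9 | C16≡C17 alkyne analogue of 22 | CCCCCC#CC[C@H](O)/C=C/[C@@H](O)[C@@H]1C[C@H]1[C@H]1C/C=C\CCC(=O)O1
F5 | step 6 | methyl (7R,4Z)-7-[(1R,2R)-2-(dimethoxymethyl)cyclopropyl]-7-hydroxyhept-4-enoate | COC(OC)[C@@H]1C[C@H]1[C@H](O)C/C=C\CCC(=O)OC
F6 | step 6 | (7R,4Z)-7-[(1R,2R)-2-(dimethoxymethyl)cyclopropyl]-7-hydroxyhept-4-enoic acid | COC(OC)[C@@H]1C[C@H]1[C@H](O)C/C=C\CCC(=O)O
F7 | step 6 | mixed anhydride of F6 and 2,4,6-trichlorobenzoic acid | COC(OC)[C@@H]1C[C@H]1[C@H](O)C/C=C\CCC(=O)OC(=O)c2c(Cl)cc(Cl)cc2Cl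
F8 | step 4 | (E)-4,4-dimethoxybut-2-en-1-ol | COC(OC)/C=C/CO
F9 | step 4 | [(1R,2R)-2-(dimethoxymethyl)cyclopropyl]methanol | COC(OC)[C@@H]1C[C@H]1CO
F10 | step 4 | (1R,2R)-2-(dimethoxymethyl)cyclopropane-1-carbaldehyde | COC(OC)[C@@H]1C[C@H]1C=O
F11 | step 4 | O-pinacolboryl derivative of 11 | COC(OC)[C@@H]1C[C@H]1[C@H](OB2OC(C)(C)C(C)(C)O2)CC=C
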